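**Retrosynthetic overview**

1. Feature used: ring B (C1'–C6') carries methoxy groups at C3' and C5' and its only carbon substituent, C2 of the pyran ring C, at C1', meta to both oxygens. It is therefore the aromatised, O-methylated form of a 5-substituted cyclohexane-1,3-dione and can be grown on a chroman whose C2 configuration is already fixed.
2. Ring B ⇐ (O-methylation, dehydrogenation, decarboxylation) 2-carbomethoxy-1,3-dione ⇐ Michael–Claisen annulation of dimethyl malonate with the (E)-enone on C2 (new bonds C1'–C2' and C3'–C4').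
3. Enone ⇐ oxidation/Wittig of the (2R)-chroman-2-ylmethanol; C6 prenyl group ⇐ lithiation between the two MOM ethers of ring A.
4. (2R)-Chroman-2-ylmethanol ⇐ racemic chroman-2-carboxylic acid, resolved covalently as its N-acyl (S)-4-benzyloxazolidinone ⇐ hydrogenation of the chromone-2-carboxylate made from 2,4,6-trihydroxyacetophenone and diethyl oxalate.
5. Ring order: ring A is bought, ring C is closed in step 1, ring B is closed in step 10 and made aromatic in step 13.

Key step: step 10

Remark on the chemistry: the two diastereomeric imides of step 4 are assumed to be separable on silica gel (or by crystallisation), and the one carrying (2R) is to be identified by X-ray analysis before it is taken on. Racemic compounds are written without stereodescriptors.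

**Route**

Step 1
Reactants: 1 2,4,6-trihydroxyacetophenone; 2 diethyl oxalate
Product: 4 ethyl 5,7-dihydroxy-4-oxo-4H-chromene-2-carboxylate, via diketo ester 3 (not isolated)
Conditions: NaOEt (5 equiv), EtOH, reflux; then conc. HCl, EtOH, reflux
Reagents that add atoms: none
Why: Crossed Claisen condensation of the methyl ketone enolate with non-enolisable diethyl oxalate, followed by acid-catalysed cyclodehydration of the 2,4-dioxobutanoate onto an ortho hydroxyl (classical chromone-2-carboxylate synthesis); the two ortho hydroxyls are equivalent, so a single chromone can form.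

Step 2
Reactants: 4 ethyl 5,7-dihydroxy-4-oxo-4H-chromene-2-carboxylate
Product: 7 ethyl 5,7-dihydroxy-3,4-dihydro-2H-chromene-2-carboxylate (racemic), via chromanone 5 (not isolated), via chroman-4-ol 6 (not isolated)
Conditions: H2 (5 bar), 10% Pd/C, AcOH, conc. HCl (cat.), 60 °C
Reagents that add atoms: none
Why: Heterogeneous catalytic hydrogenation saturates the C2–C3 double bond and, under acid, hydrogenolyses the electron-rich benzylic C4 carbonyl by way of the alcohol, the known reduction of chromone-2-carboxylates to chroman-2-carboxylates; C2 arises as a racemate, which is resolved in step 4.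

Step 3
Reactants: 7 racemic ethyl 5,7-dihydroxychroman-2-carboxylate
Product: 9 5,7-bis(methoxymethoxy)-3,4-dihydro-2H-chromene-2-carboxylic acid (racemic), via ethyl ester 8 (not isolated)
Conditions: MOMCl, iPr2NEt, CH2Cl2, 0 °C → rt; then LiOH, THF/MeOH/H2O, rt; 1 M HCl to pH 4 at 0 °C
Reagents that add atoms: chloromethyl methyl ether, COCCl; lithium hydroxide, [Li+].[OH-]
Why: Base-mediated O-alkylation of both phenols with the chloromethyl ether gives MOM ethers that later direct the lithiation and withstand all basic steps, and lithium hydroxide saponification then frees the acid for the resolution.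

Step 4
Reactants: 9 racemic 5,7-bis(methoxymethoxy)chroman-2-carboxylic acid
Product: 11 (4S)-4-benzyl-3-{[(2R)-5,7-bis(methoxymethoxy)-3,4-dihydro-2H-chromen-2-yl]carbonyl}-1,3-oxazolidin-2-one, via mixed anhydride 10 (not isolated)
Conditions: PivCl, Et3N, THF, −20 °C; then (S)-4-benzyloxazolidin-2-one, LiCl, rt; separation of the two diastereomers on silica gel
Reagents that add atoms: (4S)-4-benzyl-1,3-oxazolidin-2-one, O=C1N[C@@H](Cc2ccccc2)CO1
Why: N-Acylation of the oxazolidinone auxiliary through the pivalic mixed anhydride converts the racemic acid into two diastereomeric imides that differ only at chroman C2, so the (2R) series is selected by separation (covalent resolution) and not by induction.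

Step 5
Reactants: 11 (2R,4S)-imide
Product: 12 [(2R)-5,7-bis(methoxymethoxy)-3,4-dihydro-2H-chromen-2-yl]methanol
Conditions: LiBH4, MeOH (1 equiv), THF, 0 °C → rt
Reagents that add atoms: none
Why: Reductive cleavage of the N-acyloxazolidinone with lithium borohydride gives the primary alcohol and releases the auxiliary; no enolate is formed, so C2 keeps its configuration.

Step 6
Reactants: 12 (2R)-chroman-2-ylmethanol
Product: 13 tert-butyl{[(2R)-5,7-bis(methoxymethoxy)-3,4-dihydro-2H-chromen-2-yl]methoxy}dimethylsilane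
Conditions: TBSCl, imidazole, DMF, rt
Reagents that add atoms: tert-butyldimethylsilyl chloride, CC(C)(C)[Si](C)(C)Cl
Why: Standard silylation of a primary alcohol, needed so that no alkoxide steers or consumes the base in the next step.

Step 7
Reactants: 13 silyl ether; 14 prenyl bromide (1-bromo-3-methylbut-2-ene)
Product: 16 tert-butyl{[(2R)-5,7-bis(methoxymethoxy)-6-(3-methylbut-2-en-1-yl)-3,4-dihydro-2H-chromen-2-yl]methoxy}dimethylsilane, via aryllithium 15 (not isolated)
Conditions: n-BuLi, THF, 0 °C; then CuI (10 mol%), 14, −78 °C → rt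
Reagents that add atoms: none
Why: Directed ortho-metalation: C6 is the only ring carbon flanked by two MOM ethers, whose cooperative chelation should direct butyllithium there in preference to C8, and the aryl anion is then allylated at the primary carbon of prenyl bromide under copper catalysis (allylic substitution).

Step 8
Reactants: 16 prenylated silyl ether
Product: 17 [(2R)-5,7-bis(methoxymethoxy)-6-(3-methylbut-2-en-1-yl)-3,4-dihydro-2H-chromen-2-yl]methanol
Conditions: Bu4NF, THF, 0 °C → rt
Reagents that add atoms: none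
Why: Fluoride-induced cleavage of the silyl ether; MOM ethers and the prenyl group are inert.

Step 9
Reactants: 17 prenylated alcohol; 18 1-(triphenylphosphoranylidene)propan-2-one
Product: 20 (3E)-4-[(2R)-5,7-bis(methoxymethoxy)-6-(3-methylbut-2-en-1-yl)-3,4-dihydro-2H-chromen-2-yl]but-3-en-2-one, via aldehyde 19 (not isolated)
Conditions: Dess–Martin periodinane, pyridine, CH2Cl2, 0 °C → rt; then 18, rt → 40 °C
Reagents that add atoms: none
Why: Dess–Martin oxidation to the α-aryloxy aldehyde, followed in the same flask by Wittig olefination with the ketone-stabilised ylide, which gives the (E)-enone and avoids isolating the epimerisable aldehyde.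

Step 10
Reactants: 20 (E)-enone; 21 dimethyl malonate
Product: 23 methyl 6-[(2R)-5,7-bis(methoxymethoxy)-6-(3-methylbut-2-en-1-yl)-3,4-dihydro-2H-chromen-2-yl]-2,4-dioxocyclohexane-1-carboxylate (diastereomer mixture), via Michael adduct 22 (not isolated)
Conditions: 21 (1.3 equiv), NaOMe (1.1 equiv), MeOH, 0 °C → rt; then reflux; 1 M HCl to pH 3 at 0 °C
Reagents that add atoms: none
Why: Sodium dimethyl malonate adds in conjugate fashion to the β-carbon of the enone (new bond C1'–C2'), and after proton transfer the methyl-ketone enolate attacks one of the two ester carbonyls with loss of methoxide (new bond C3'–C4'), so the sequence ends at the doubly stabilised enolate of the 2-carbomethoxy-1,3-dione. The closest known reaction is the classical Michael–Claisen synthesis of 5-substituted cyclohexane-1,3-diones (dimedone type) from an enone and a malonate. The carbocycle closes in the 6-exo-trig mode, an enolate carbon attacking an ester carbonyl as in a Dieckmann condensation. The two new stereocentres (ring carbons 1 and 6 of the cyclohexane) form without control and need none, since the first is lost on decarboxylation and the second becomes an aromatic carbon. The selectivity that matters is conjugate addition over deprotonation at chroman C2, the γ-position of the enone, which would scramble the only lasting stereocentre; it should be secured by the preformed, weakly basic and soft malonate anion with no excess methoxide at low temperature, and by heating for the Claisen closure only after the enone is consumed, when C2–H is no longer vinylogously acidic.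

Step 11
Reactants: 23 keto ester
Product: 25 5-[(2R)-5,7-bis(methoxymethoxy)-6-(3-methylbut-2-en-1-yl)-3,4-dihydro-2H-chromen-2-yl]cyclohexane-1,3-dione, via keto acid 24 (not isolated)
Conditions: 2 M aq. NaOH, MeOH, 70 °C; then AcOH to pH 4–5, 60 °C
Reagents that add atoms: none
Why: Saponification of the methyl ester and decarboxylation of the resulting β-keto acid on gentle warming at a pH that the MOM ethers tolerate; the ring carbon that carried the ester becomes CH2 and the carbon bearing the chroman becomes C5 of a symmetric dione, so both uncontrolled centres of step 10 disappear.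

Step 12
Reactants: 25 dione
Product: 26 3-methoxy-5-[(2R)-5,7-bis(methoxymethoxy)-6-(3-methylbut-2-en-1-yl)-3,4-dihydro-2H-chromen-2-yl]cyclohex-2-en-1-one (both configurations at ring carbon 5)
Conditions: Me2SO4, K2CO3, acetone, reflux
Reagents that add atoms: dimethyl sulfate, COS(=O)(=O)OC
Why: O-Alkylation of the dione enolate by the hard electrophile dimethyl sulfate gives the vinylogous ester; the two carbonyls are equivalent, so one constitution results, and the new centre at ring carbon 5 forms as a mixture that is erased in step 13.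

Step 13
Reactants: 26 methyl enol ether
Product: 31 3-methoxy-5-[(2R)-5,7-bis(methoxymethoxy)-6-(3-methylbut-2-en-1-yl)-3,4-dihydro-2H-chromen-2-yl]phenol, via lithium enolate 27 (not isolated), via selenide 28 (not isolated), via selenoxide 29 (not isolated), via dienone 30 (not isolated)
Conditions: LiN(iPr)2, THF, −78 °C; PhSeCl, −78 °C; then 30% H2O2, pyridine, CH2Cl2, 0 °C → rt
Reagents that add atoms: none
Why: Kinetic α'-deprotonation of the vinylogous ester, selenenylation trans to the neighbouring substituent and selenoxide syn-elimination toward C5–H give the cross-conjugated dienone, which tautomerises at once to the phenol (known aromatisation of 3-alkoxycyclohex-2-enones); chroman C2 is not acidic in any of these species.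

Step 14
Reactants: 31 phenol
Product: 32 (2R)-2-(3,5-dimethoxyphenyl)-5,7-bis(methoxymethoxy)-6-(3-methylbut-2-en-1-yl)-3,4-dihydro-2H-chromene
Conditions: MeI, K2CO3, acetone, reflux
Reagents that add atoms: iodomethane, CI
Why: Williamson O-methylation of the single free phenol completes the 3',5'-dimethoxy pattern of ring B while ring A stays masked as MOM ethers.

Step 15
Reactants: 32 bis-MOM ether
Product: 33 (2R)-2-(3,5-dimethoxyphenyl)-6-(3-methylbut-2-en-1-yl)-3,4-dihydro-2H-chromene-5,7-diol (target)
Conditions: HCl (1.25 M in MeOH), 0 °C → rt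
Reagents that add atoms: none
Why: Acid-catalysed acetal exchange removes both MOM groups as dimethoxymethane, the aryl methyl ethers are inert, the low temperature should keep the prenyl group from adding to the flanking phenols, and C2 cannot ionise because a 3,5-dimethoxyphenyl group does not stabilise a benzylic cation.

**Compound list**

1 | 2,4,6-trihydroxyacetophenone | CC(=O)c1c(O)cc(O)cc1O | starting material
2 | diethyl oxalate | CCOC(=O)C(=O)OCC | starting material
3 | ethyl 2,4-dioxo-4-(2,4,6-trihydroxyphenyl)butanoate (not isolated) | CCOC(=O)C(=O)CC(=O)c1c(O)cc(O)cc1O | intermediate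
4 | ethyl 5,7-dihydroxy-4-oxo-4H-chromene-2-carboxylate | CCOC(=O)c1cc(=O)c2c(O)cc(O)cc2o1 | intermediate
5 | ethyl 5,7-dihydroxy-4-oxo-3,4-dihydro-2H-chromene-2-carboxylate (racemic, not isolated) | CCOC(=O)C1CC(=O)c2c(O)cc(O)cc2O1 | intermediate
6 | ethyl 4,5,7-trihydroxy-3,4-dihydro-2H-chromene-2-carboxylate (racemic mixture of diastereomers, not isolated) | CCOC(=O)C1CC(O)c2c(O)cc(O)cc2O1 | intermediate
7 | ethyl 5,7-dihydroxy-3,4-dihydro-2H-chromene-2-carboxylate (racemic) | CCOC(=O)C1CCc2c(O)cc(O)cc2O1 | intermediate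
8 | ethyl 5,7-bis(methoxymethoxy)-3,4-dihydro-2H-chromene-2-carboxylate (racemic, not isolated) | CCOC(=O)C1CCc2c(OCOC)cc(OCOC)cc2O1 | intermediate
9 | 5,7-bis(methoxymethoxy)-3,4-dihydro-2H-chromene-2-carboxylic acid (racemic) | OC(=O)C1CCc2c(OCOC)cc(OCOC)cc2O1 | intermediate
10 | 5,7-bis(methoxymethoxy)-3,4-dihydro-2H-chromene-2-carboxylic 2,2-dimethylpropanoic anhydride (racemic, not isolated) | CC(C)(C)C(=O)OC(=O)C1CCc2c(OCOC)cc(OCOC)cc2O1 | intermediate
11 | (4S)-4-benzyl-3-{[(2R)-5,7-bis(methoxymethoxy)-3,4-dihydro-2H-chromen-2-yl]carbonyl}-1,3-oxazolidin-2-one | O=C1OC[C@H](Cc2ccccc2)N1C(=O)[C@H]3CCc4c(OCOC)cc(OCOC)cc4O3 | intermediate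
12 | [(2R)-5,7-bis(methoxymethoxy)-3,4-dihydro-2H-chromen-2-yl]methanol | OC[C@H]1CCc2c(OCOC)cc(OCOC)cc2O1 | intermediate
13 | tert-butyl{[(2R)-5,7-bis(methoxymethoxy)-3,4-dihydro-2H-chromen-2-yl]methoxy}dimethylsilane | CC(C)(C)[Si](C)(C)OC[C@H]1CCc2c(OCOC)cc(OCOC)cc2O1 | intermediate
14 | prenyl bromide (1-bromo-3-methylbut-2-ene) | CC(C)=CCBr | starting material
15 | C6-lithio derivative of 13 (not isolated) | CC(C)(C)[Si](C)(C)OC[C@H]1CCc2c(OCOC)c([Li])c(OCOC)cc2O1 | intermediate
16 | tert-butyl{[(2R)-5,7-bis(methoxymethoxy)-6-(3-methylbut-2-en-1-yl)-3,4-dihydro-2H-chromen-2-yl]methoxy}dimethylsilane | CC(C)(C)[Si](C)(C)OC[C@H]1CCc2c(OCOC)c(CC=C(C)C)c(OCOC)cc2O1 | intermediate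
17 | [(2R)-5,7-bis(methoxymethoxy)-6-(3-methylbut-2-en-1-yl)-3,4-dihydro-2H-chromen-2-yl]methanol | OC[C@H]1CCc2c(OCOC)c(CC=C(C)C)c(OCOC)cc2O1 | intermediate
18 | 1-(triphenylphosphoranylidene)propan-2-one | CC(=O)C=P(c1ccccc1)(c1ccccc1)c1ccccc1 | starting material
19 | (2R)-5,7-bis(methoxymethoxy)-6-(3-methylbut-2-en-1-yl)-3,4-dihydro-2H-chromene-2-carbaldehyde (not isolated) | O=C[C@H]1CCc2c(OCOC)c(CC=C(C)C)c(OCOC)cc2O1 | intermediate
20 | (3E)-4-[(2R)-5,7-bis(methoxymethoxy)-6-(3-methylbut-2-en-1-yl)-3,4-dihydro-2H-chromen-2-yl]but-3-en-2-one (key-step precursor) | CC(=O)/C=C/[C@H]1CCc2c(OCOC)c(CC=C(C)C)c(OCOC)cc2O1 | intermediate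
21 | dimethyl malonate | COC(=O)CC(=O)OC | starting material
22 | dimethyl 2-{1-[(2R)-5,7-bis(methoxymethoxy)-6-(3-methylbut-2-en-1-yl)-3,4-dihydro-2H-chromen-2-yl]-3-oxobutyl}propanedioate (both configurations at the new centre, not isolated) | COC(=O)C(C(=O)OC)C(CC(C)=O)[C@H]1CCc2c(OCOC)c(CC=C(C)C)c(OCOC)cc2O1 | intermediate
23 | methyl 6-[(2R)-5,7-bis(methoxymethoxy)-6-(3-methylbut-2-en-1-yl)-3,4-dihydro-2H-chromen-2-yl]-2,4-dioxocyclohexane-1-carboxylate (mixture at ring carbons 1 and 6; key-step product) | COC(=O)C1C(=O)CC(=O)CC1[C@H]2CCc3c(OCOC)c(CC=C(C)C)c(OCOC)cc3O2 | intermediate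
24 | 6-[(2R)-5,7-bis(methoxymethoxy)-6-(3-methylbut-2-en-1-yl)-3,4-dihydro-2H-chromen-2-yl]-2,4-dioxocyclohexane-1-carboxylic acid (mixture, not isolated) | OC(=O)C1C(=O)CC(=O)CC1[C@H]2CCc3c(OCOC)c(CC=C(C)C)c(OCOC)cc3O2 | intermediate
25 | 5-[(2R)-5,7-bis(methoxymethoxy)-6-(3-methylbut-2-en-1-yl)-3,4-dihydro-2H-chromen-2-yl]cyclohexane-1,3-dione | O=C1CC(=O)CC(C1)[C@H]2CCc3c(OCOC)c(CC=C(C)C)c(OCOC)cc3O2 | intermediate
26 | 3-methoxy-5-[(2R)-5,7-bis(methoxymethoxy)-6-(3-methylbut-2-en-1-yl)-3,4-dihydro-2H-chromen-2-yl]cyclohex-2-en-1-one (both configurations at ring carbon 5) | COC1=CC(=O)CC(C1)[C@H]2CCc3c(OCOC)c(CC=C(C)C)c(OCOC)cc3O2 | intermediate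
27 | lithium 3-methoxy-5-[(2R)-5,7-bis(methoxymethoxy)-6-(3-methylbut-2-en-1-yl)-3,4-dihydro-2H-chromen-2-yl]cyclohexa-1,3-dien-1-olate (not isolated) | COC1=CC(O[Li])=CC(C1)[C@H]2CCc3c(OCOC)c(CC=C(C)C)c(OCOC)cc3O2 | intermediate
28 | 3-methoxy-6-(phenylselanyl)-5-[(2R)-5,7-bis(methoxymethoxy)-6-(3-methylbut-2-en-1-yl)-3,4-dihydro-2H-chromen-2-yl]cyclohex-2-en-1-one (not isolated) | COC1=CC(=O)C([Se]c2ccccc2)C(C1)[C@H]3CCc4c(OCOC)c(CC=C(C)C)c(OCOC)cc4O3 | intermediate
29 | 3-methoxy-6-(phenylseleninyl)-5-[(2R)-5,7-bis(methoxymethoxy)-6-(3-methylbut-2-en-1-yl)-3,4-dihydro-2H-chromen-2-yl]cyclohex-2-en-1-one (not isolated) | COC1=CC(=O)C([Se](=O)c2ccccc2)C(C1)[C@H]3CCc4c(OCOC)c(CC=C(C)C)c(OCOC)cc4O3 | intermediate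
30 | 3-methoxy-5-[(2R)-5,7-bis(methoxymethoxy)-6-(3-methylbut-2-en-1-yl)-3,4-dihydro-2H-chromen-2-yl]cyclohexa-2,5-dien-1-one (not isolated) | COC1=CC(=O)C=C(C1)[C@H]2CCc3c(OCOC)c(CC=C(C)C)c(OCOC)cc3O2 | intermediate
31 | 3-methoxy-5-[(2R)-5,7-bis(methoxymethoxy)-6-(3-methylbut-2-en-1-yl)-3,4-dihydro-2H-chromen-2-yl]phenol | COc1cc(O)cc(c1)[C@H]2CCc3c(OCOC)c(CC=C(C)C)c(OCOC)cc3O2 | intermediate
32 | (2R)-2-(3,5-dimethoxyphenyl)-5,7-bis(methoxymethoxy)-6-(3-methylbut-2-en-1-yl)-3,4-dihydro-2H-chromene | COc1cc(OC)cc(c1)[C@H]2CCc3c(OCOC)c(CC=C(C)C)c(OCOC)cc3O2 | intermediate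
33 | (2R)-2-(3,5-dimethoxyphenyl)-6-(3-methylbut-2-en-1-yl)-3,4-dihydro-2H-chromene-5,7-diol | COc1cc(OC)cc(c1)[C@H]2CCc3c(O)c(CC=C(C)C)c(O)cc3O2 | target

**Step count and risks**

Total step count: 15. Longest linear sequence: 15 steps (1 → 33); all other partners are purchased.

Steps most likely to fail:

1. Step 10 (key step). What may go wrong: deprotonation at the γ-carbon of the enone (chroman C2) before the conjugate addition, with loss of configuration or migration of the double bond, or a Michael adduct that does not close to the ring. The fallback sets out from alcohol 17 and comes back at 23. Alcohol 17 is oxidised as in step 9 and aldehyde 19 is trapped in the flask with methyl (triphenylphosphoranylidene)acetate (CH2Cl2, rt) to give methyl (2E)-3-[(2R)-5,7-bis(methoxymethoxy)-6-(3-methylbut-2-en-1-yl)-3,4-dihydro-2H-chromen-2-yl]prop-2-enoate F1, whose γ-hydrogen is much less acidic than that of the enone. F1 is heated with methyl acetoacetate and NaOMe in MeOH; the acetoacetate anion adds to the β-carbon to give dimethyl 2-acetyl-3-[(2R)-5,7-bis(methoxymethoxy)-6-(3-methylbut-2-en-1-yl)-3,4-dihydro-2H-chromen-2-yl]pentanedioate F2, which is not isolated. Its acetyl methyl group then closes onto the remote ester (the acetoacetate/enoate variant of the Michael–Claisen annulation), and after acidification to pH 3 the same keto ester 23 results.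

2. Step 7. What may go wrong: competing metalation at C8, between the C7 MOM ether and the ring oxygen, so that the prenyl group enters at the wrong position. The fallback sets out from 13 and comes back at 16. C8 is first blocked by electrophilic bromination (N-bromosuccinimide, CH2Cl2, 0 °C), which in 5,7-dialkoxychromans is expected to take place at C8, to give {[(2R)-8-bromo-5,7-bis(methoxymethoxy)-3,4-dihydro-2H-chromen-2-yl]methoxy}(tert-butyl)dimethylsilane F3. The only remaining ring hydrogen, at C6, is removed with lithium 2,2,6,6-tetramethylpiperidide (from n-BuLi and the amine, THF, −78 °C), an amide base that does not exchange bromine, to give the 8-bromo-6-lithio compound F4. F4 is prenylated as in step 7 (CuI cat., 14) to the 8-bromo-6-prenyl silyl ether F5. Bromine–lithium exchange (t-BuLi, 2 equiv, THF, −78 °C) gives the 8-lithio compound F6, and a methanol quench returns 16.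

3. Step 13. What may go wrong: addition of the selenium electrophile to the prenyl double bond, oxidation of that double bond by the peroxide and selenium by-products, or incomplete syn-elimination. The fallback sets out from 26 and comes back at 31. Enolate 27 (LiN(iPr)2, THF, −78 °C) is trapped with Me3SiCl to give {3-methoxy-5-[(2R)-5,7-bis(methoxymethoxy)-6-(3-methylbut-2-en-1-yl)-3,4-dihydro-2H-chromen-2-yl]cyclohexa-1,3-dien-1-yl}oxy(trimethyl)silane F7. F7 is dehydrogenated with Pd(OAc)2 (1 equiv, MeCN, rt; Saegusa–Ito oxidation) to dienone 30, which tautomerises to phenol 31. No electrophilic selenium or peroxide is used.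

**Further compounds**

F1 | step 10 | methyl (2E)-3-[(2R)-5,7-bis(methoxymethoxy)-6-(3-methylbut-2-en-1-yl)-3,4-dihydro-2H-chromen-2-yl]prop-2-enoate | COC(=O)/C=C/[C@H]1CCc2c(OCOC)c(CC=C(C)C)c(OCOC)cc2O1
F2 | step 10 | dimethyl 2-acetyl-3-[(2R)-5,7-bis(methoxymethoxy)-6-(3-methylbut-2-en-1-yl)-3,4-dihydro-2H-chromen-2-yl]pentanedioate | COC(=O)CC(C(C(C)=O)C(=O)OC)[C@H]1CCc2c(OCOC)c(CC=C(C)C)c(OCOC)cc2O1
F3 | step 7 | {[(2R)-8-bromo-5,7-bis(methoxymethoxy)-3,4-dihydro-2H-chromen-2-yl]methoxy}(tert-butyl)dimethylsilane | CC(C)(C)[Si](C)(C)OC[C@H]1CCc2c(OCOC)cc(OCOC)c(Br)c2O1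
F4 | step 7 | C6-lithio derivative of F3 | CC(C)(C)[Si](C)(C)OC[C@H]1CCc2c(OCOC)c([Li])c(OCOC)c(Br)c2O1
F5 | step 7 | {[(2R)-8-bromo-5,7-bis(methoxymethoxy)-6-(3-methylbut-2-en-1-yl)-3,4-dihydro-2H-chromen-2-yl]methoxy}(tert-butyl)dimethylsilane | CC(C)(C)[Si](C)(C)OC[C@H]1CCc2c(OCOC)c(CC=C(C)C)c(OCOC)c(Br)c2O1
F6 | step 7 | C8-lithio derivative of 16 | CC(C)(C)[Si](C)(C)OC[C@H]1CCc2c(OCOC)c(CC=C(C)C)c(OCOC)c([Li])c2O1
F7 | step 13 | {3-methoxy-5-[(2R)-5,7-bis(methoxymethoxy)-6-(3-methylbut-2-en-1-yl)-3,4-dihydro-2H-chromen-2-yl]cyclohexa-1,3-dien-1-yl}oxy(trimethyl)silane | COC1=CC(O[Si](C)(C)C)=CC(C1)[C@H]2CCc3c(OCOC)c(CC=C(C)C)c(OCOC)cc3O2
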